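## Retrosynthetic overview

- **Feature:** the target is a 2,4,5-trisubstituted oxazole. C5 is bonded to indole C3. C4 (iodine) and C2 (pyrrol-2-yl) carry groups that can replace C-H later, so C5 can be the former formyl carbon of an indole-3-carbaldehyde.
- **Late disconnections:** the two N-H groups are released last (pyrrole Boc, indole Si(iPr)3). Before that, the oxazole C2-pyrrole C2 bond is made by a C2-selective Suzuki-Miyaura coupling of a 2,4-diiodooxazole.
- **Iodines:** both go back to C-H. C2 is iodinated by lithiation and quench, and C4 by iodination of the ring-opened isocyano enolate of the 2-lithiooxazole.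
- **Key disconnection:** oxazole C4-C5 and O1-C2. TosMIC supplies C4, N3 and C2. 6-Bromo-4-methoxy-1H-indole-3-carbaldehyde supplies C5 and O1, and is made by Vilsmeier-Haack formylation of the bought indole.
- **Ring order:** the indole is bought, the oxazole is built on it (the only ring closure of the route), and the pyrrole is attached preformed.

Key step: step 2

Assumption: 6-bromo-4-methoxy-1H-indole, TosMIC and 1-Boc-pyrrole-2-boronic acid are bought; the target holds no stereocentre and its biaryl bonds rotate freely, so no stereocontrol is required.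

## Route

Step 1
Reactants: 1 6-bromo-4-methoxy-1H-indole
Product: 3 6-bromo-4-methoxy-1H-indole-3-carbaldehyde, via indol-3-ylmethylidene dimethyliminium salt 2 (not isolated)
Conditions: POCl3 (1.2 equiv), DMF, 0 °C to 40 °C; then aq NaOH, 0 °C to rt
Reagents that add atoms: N,N-dimethylformamide CN(C)C=O; water O
Why: Vilsmeier-Haack formylation, in which the chloroiminium ion from DMF and POCl3 attacks the enamine-like C3, the most nucleophilic carbon of the indole, and basic hydrolysis of 2 releases the aldehyde while the aryl bromide and the methyl ether stay inert.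

Step 2
Reactants: 3 6-bromo-4-methoxy-1H-indole-3-carbaldehyde; 4 p-toluenesulfonylmethyl isocyanide (TosMIC)
Product: 6 5-(6-bromo-4-methoxy-1H-indol-3-yl)-1,3-oxazole, via trans-4-tosyl-4,5-dihydrooxazole 5 (not isolated)
Conditions: 4 (1.2 equiv), K2CO3 (2.5 equiv), MeOH, reflux
Reagents that add atoms: p-toluenesulfonylmethyl isocyanide (compound 4) Cc1ccc(S(=O)(=O)C[N+]#[C-])cc1
Why: This is the van Leusen oxazole synthesis, a base-mediated formal [3+2] annulation: carbonate deprotonates the CH2 of 4, which is acidified by the sulfonyl and isocyano groups, and the carbanion adds to the formyl carbon of 3 to make the C4-C5 bond. The alkoxide so formed attacks the terminal isocyanide carbon in a 5-endo-dig closure that makes the O1-C2 bond and, after protonation at C2, gives oxazoline 5. Base-induced 1,2-elimination of H-5 and the C4 sulfinate then aromatises the ring to 6. The two stereocentres of 5 (C4 and C5, trans expected) are transient and vanish in this elimination, so no stereocentre has to be controlled. Regiochemistry is fixed by connectivity, because the formyl carbon can only become C5 while C2-H and C4-H stay free for the later ordered iodinations, and chemoselectivity rests on 3 having no enolisable hydrogen and on the aryl bromide and methyl ether being inert to K2CO3 in methanol. The formyl group is a vinylogous formamide next to the peri 4-methoxy group and the N-H is partly deprotonated, which slows the addition; refluxing protic solvent keeps neutral 3 available and a slight excess of 4 covers its decay, and N-unprotected indole-3-carbaldehydes are established substrates of this reaction.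

Step 3
Reactants: 6 5-(6-bromo-4-methoxy-1H-indol-3-yl)-1,3-oxazole
Product: 8 5-[6-bromo-4-methoxy-1-(triisopropylsilyl)-1H-indol-3-yl]-1,3-oxazole, via sodium indolide 7 (not isolated)
Conditions: NaH (1.1 equiv), THF, 0 °C; iPr3SiCl (1.2 equiv), 0 °C to rt
Reagents that add atoms: chlorotriisopropylsilane CC(C)[Si](Cl)(C(C)C)C(C)C
Why: N-silylation of an indolide, in which NaH removes the indole N-H (far more acidic than oxazole C2-H) and salt 7 attacks silicon through nitrogen, giving a base-stable group that removes the acidic proton before the lithiations and shields indole C2 and C7.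

Step 4
Reactants: 8 5-[6-bromo-4-methoxy-1-(triisopropylsilyl)-1H-indol-3-yl]-1,3-oxazole
Product: 12 5-[6-bromo-4-methoxy-1-(triisopropylsilyl)-1H-indol-3-yl]-4-iodo-1,3-oxazole, via 2-lithiooxazole 9 (not isolated), via ring-opened lithium isocyanoenolate 10 (not isolated), via alpha-iodo isocyano ketone 11 (not isolated)
Conditions: LiN(SiMe3)2 (1.3 equiv), THF-DMPU, -78 °C; I2 (1.2 equiv) in THF, -78 °C
Reagents that add atoms: iodine II
Why: C4 iodination of a 5-substituted oxazole through the ring-chain equilibrium of its 2-lithio derivative, in which LiN(SiMe3)2 removes only C2-H, 9 opens to enolate 10, the strongly coordinating cosolvent DMPU favours and activates this open form so that iodine is taken up at the enolate carbon (former C4) to give 11, and enolisation with re-closure restores the aromatic ring bearing C2-H, the amide base causing no bromine-lithium exchange.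

Step 5
Reactants: 12 5-[6-bromo-4-methoxy-1-(triisopropylsilyl)-1H-indol-3-yl]-4-iodo-1,3-oxazole
Product: 14 5-[6-bromo-4-methoxy-1-(triisopropylsilyl)-1H-indol-3-yl]-2,4-diiodo-1,3-oxazole, via 4-iodo-2-lithiooxazole 13 (not isolated)
Conditions: LiN(SiMe3)2 (1.2 equiv), THF, -78 °C; I2 (1.3 equiv) in THF, -78 °C to -40 °C
Reagents that add atoms: iodine II
Why: Deprotonation-iodination (metalation and electrophilic quench), in which C2-H is the only acidic C-H left, C4 is already substituted so that 13 can only give an aromatic product by taking up iodine at C2, and LiN(SiMe3)2 at low temperature exchanges neither iodine nor bromine.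

Step 6
Reactants: 14 5-[6-bromo-4-methoxy-1-(triisopropylsilyl)-1H-indol-3-yl]-2,4-diiodo-1,3-oxazole; 15 1-(tert-butoxycarbonyl)pyrrole-2-boronic acid
Product: 16 tert-butyl 2-{5-[6-bromo-4-methoxy-1-(triisopropylsilyl)-1H-indol-3-yl]-4-iodo-1,3-oxazol-2-yl}-1H-pyrrole-1-carboxylate
Conditions: 15 (1.1 equiv), Pd(PPh3)4 (5 mol %), 2 M aq Na2CO3, 1,2-dimethoxyethane, 60 °C
Reagents that add atoms: 1-(tert-butoxycarbonyl)pyrrole-2-boronic acid (compound 15) CC(C)(C)OC(=O)n1cccc1B(O)O
Why: Site-selective Suzuki-Miyaura coupling, in which zerovalent palladium inserts fastest into the carbon-iodine bond at C2 (between O1 and N3, most electron-poor and unhindered), whereas the C4 iodine is screened by the neighbouring 4-methoxy-1-silylindol-3-yl group and the aryl carbon-bromine bond is intrinsically slower, so about one equivalent of 15 at moderate temperature should couple at C2 only.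

Step 7
Reactants: 16 tert-butyl 2-{5-[6-bromo-4-methoxy-1-(triisopropylsilyl)-1H-indol-3-yl]-4-iodo-1,3-oxazol-2-yl}-1H-pyrrole-1-carboxylate
Product: 17 tert-butyl 2-[5-(6-bromo-4-methoxy-1H-indol-3-yl)-4-iodo-1,3-oxazol-2-yl]-1H-pyrrole-1-carboxylate
Conditions: Bu4NF (1.2 equiv), AcOH (1.2 equiv), THF, 0 °C
Reagents that add atoms: none
Why: Fluoride-induced N-desilylation, in which fluoride attacks silicon and expels the stabilised indolide that acetic acid protonates at once, so the medium stays near neutral and the Boc group, both halogens and the oxazole are left untouched.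

Step 8
Reactants: 17 tert-butyl 2-[5-(6-bromo-4-methoxy-1H-indol-3-yl)-4-iodo-1,3-oxazol-2-yl]-1H-pyrrole-1-carboxylate
Product: 18 5-(6-bromo-4-methoxy-1H-indol-3-yl)-4-iodo-2-(1H-pyrrol-2-yl)-1,3-oxazole (target)
Conditions: K2CO3 (2 equiv), MeOH-THF, rt to 40 °C
Reagents that add atoms: none
Why: Base-catalysed methanolysis of an N-acylpyrrole-type carbamate, in which the pyrrolide is a good leaving group so that methoxide attacks the Boc carbonyl and frees the pyrrole N-H without acid, which could protodeiodinate or polymerise the electron-rich product.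

## Compound list

1 | 6-bromo-4-methoxy-1H-indole | COc1cc(Br)cc2[nH]ccc12 | starting material
2 | [(6-bromo-4-methoxy-1H-indol-3-yl)methylidene]dimethylammonium dichlorophosphate | COc1cc(Br)cc2[nH]cc(C=[N+](C)C)c12.[O-]P(=O)(Cl)Cl | intermediate
3 | 6-bromo-4-methoxy-1H-indole-3-carbaldehyde | COc1cc(Br)cc2[nH]cc(C=O)c12 | intermediate
4 | p-toluenesulfonylmethyl isocyanide (TosMIC) | Cc1ccc(S(=O)(=O)C[N+]#[C-])cc1 | starting material
5 | (±)-trans-5-(6-bromo-4-methoxy-1H-indol-3-yl)-4-tosyl-4,5-dihydro-1,3-oxazole (one enantiomer drawn) | COc1cc(Br)cc2[nH]cc([C@@H]3OC=N[C@H]3S(=O)(=O)c4ccc(C)cc4)c12 | intermediate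
6 | 5-(6-bromo-4-methoxy-1H-indol-3-yl)-1,3-oxazole | COc1cc(Br)cc2[nH]cc(-c3cnco3)c12 | intermediate
7 | sodium 6-bromo-4-methoxy-3-(1,3-oxazol-5-yl)indol-1-ide | COc1cc(Br)cc2[n-]cc(-c3cnco3)c12.[Na+] | intermediate
8 | 5-[6-bromo-4-methoxy-1-(triisopropylsilyl)-1H-indol-3-yl]-1,3-oxazole | COc1cc(Br)cc2n([Si](C(C)C)(C(C)C)C(C)C)cc(-c3cnco3)c12 | intermediate
9 | 5-[6-bromo-4-methoxy-1-(triisopropylsilyl)-1H-indol-3-yl]-2-lithio-1,3-oxazole | COc1cc(Br)cc2n([Si](C(C)C)(C(C)C)C(C)C)cc(-c3cnc([Li])o3)c12 | intermediate
10 | lithium (Z)-1-[6-bromo-4-methoxy-1-(triisopropylsilyl)-1H-indol-3-yl]-2-isocyanoethen-1-olate | COc1cc(Br)cc2n([Si](C(C)C)(C(C)C)C(C)C)cc(/C([O-])=C/[N+]#[C-])c12.[Li+] | intermediate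
11 | 1-[6-bromo-4-methoxy-1-(triisopropylsilyl)-1H-indol-3-yl]-2-iodo-2-isocyanoethan-1-one (racemic) | COc1cc(Br)cc2n([Si](C(C)C)(C(C)C)C(C)C)cc(C(=O)C(I)[N+]#[C-])c12 | intermediate
12 | 5-[6-bromo-4-methoxy-1-(triisopropylsilyl)-1H-indol-3-yl]-4-iodo-1,3-oxazole | COc1cc(Br)cc2n([Si](C(C)C)(C(C)C)C(C)C)cc(-c3ocnc3I)c12 | intermediate
13 | 5-[6-bromo-4-methoxy-1-(triisopropylsilyl)-1H-indol-3-yl]-4-iodo-2-lithio-1,3-oxazole | COc1cc(Br)cc2n([Si](C(C)C)(C(C)C)C(C)C)cc(-c3oc([Li])nc3I)c12 | intermediate
14 | 5-[6-bromo-4-methoxy-1-(triisopropylsilyl)-1H-indol-3-yl]-2,4-diiodo-1,3-oxazole | COc1cc(Br)cc2n([Si](C(C)C)(C(C)C)C(C)C)cc(-c3oc(I)nc3I)c12 | intermediate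
15 | 1-(tert-butoxycarbonyl)pyrrole-2-boronic acid | CC(C)(C)OC(=O)n1cccc1B(O)O | starting material
16 | tert-butyl 2-{5-[6-bromo-4-methoxy-1-(triisopropylsilyl)-1H-indol-3-yl]-4-iodo-1,3-oxazol-2-yl}-1H-pyrrole-1-carboxylate | COc1cc(Br)cc2n([Si](C(C)C)(C(C)C)C(C)C)cc(-c3oc(-c4cccn4C(=O)OC(C)(C)C)nc3I)c12 | intermediate
17 | tert-butyl 2-[5-(6-bromo-4-methoxy-1H-indol-3-yl)-4-iodo-1,3-oxazol-2-yl]-1H-pyrrole-1-carboxylate | COc1cc(Br)cc2[nH]cc(-c3oc(-c4cccn4C(=O)OC(C)(C)C)nc3I)c12 | intermediate
18 | 5-(6-bromo-4-methoxy-1H-indol-3-yl)-4-iodo-2-(1H-pyrrol-2-yl)-1,3-oxazole (CNP0134885.0) | COc1cc(Br)cc2[nH]cc(-c3oc(-c4ccc[nH]4)nc3I)c12 | target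

## Step count and risks

Total step count: 8.
Longest linear sequence: 8 steps (1 to 18); 4 and 15 are bought and enter in steps 2 and 6.

**Step 2 (key step).**
- What may go wrong: the TosMIC anion has to add to a formyl group that is weakened by vinylogous amide resonance and by reversible N-H deprotonation, and crowded by the peri methoxy group. The addition may be slower than the base-induced decay of the isocyanide, so conversion may stall.
- Fallback: the oxazole C5-indole C3 bond is made by cross-coupling of a preformed oxazole instead of by ring construction.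
  - It sets out from 1, which I2 and KOH in DMF should iodinate at C3 to 6-bromo-3-iodo-4-methoxy-1H-indole F1.
  - F1 is deprotonated at once with NaH in THF to sodium 6-bromo-3-iodo-4-methoxyindol-1-ide F2. Silylation with iPr3SiCl gives 6-bromo-3-iodo-4-methoxy-1-(triisopropylsilyl)-1H-indole F3.
  - A Suzuki-Miyaura coupling follows at the carbon-iodine bond with bought 2-(triisopropylsilyl)oxazole-5-boronic acid pinacol ester (CC(C)[Si](C(C)C)(C(C)C)c1ncc(B2OC(C)(C)C(C)(C)O2)o1), using Pd(PPh3)4 and aq Na2CO3 in 1,4-dioxane. It should give 5-[6-bromo-4-methoxy-1-(triisopropylsilyl)-1H-indol-3-yl]-2-(triisopropylsilyl)-1,3-oxazole F4.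
  - Dilute aq HCl in THF should cleave only the labile oxazole C2-silicon bond. The route is rejoined at 8.

**Step 4.**
- What may go wrong: iodine may be delivered to C2 of the closed lithio form instead of C4 of the open form. Proton exchange between the freshly iodinated species and unreacted anion may also leave conversion incomplete and cause some double iodination. The double iodination is harmless, since it leads to the product of step 5.
- Fallback: the anionic mechanism is replaced by electrophilic aromatic substitution.
  - It sets out from 8 and uses N-iodosuccinimide in DMF at rt to 50 °C.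
  - Attack should occur at oxazole C4, because the cation at C5 is stabilised by O1 and by the indol-3-yl group.
  - Indole C2 and C7 are shielded by the Si(iPr)3 group, and C5 of the indole is wedged between methoxy and bromine.
  - The route is rejoined at 12. Compounds outside the list: none F0.

**Step 6.**
- What may go wrong: palladium may insert at the C4 iodine or at the aryl bromine, double coupling may occur, and the pyrrole boronic acid may protodeboronate in warm aqueous base.
- Fallback: a Negishi coupling at room temperature without water or base, which should sharpen the rate differences and removes the boron reagent.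
  - Bought tert-butyl pyrrole-1-carboxylate (CC(C)(C)OC(=O)n1cccc1) is metalated with lithium 2,2,6,6-tetramethylpiperidide in THF at -78 °C to tert-butyl 2-lithio-1H-pyrrole-1-carboxylate F5.
  - F5 is transmetalated with ZnCl2 to [1-(tert-butoxycarbonyl)-1H-pyrrol-2-yl]zinc chloride F6.
  - The fallback sets out from 14, which is coupled with one equivalent of this zinc reagent under Pd(PPh3)4 in THF at rt. The route is rejoined at 16.

## Further compounds

F1 | step 2 | 6-bromo-3-iodo-4-methoxy-1H-indole | COc1cc(Br)cc2[nH]cc(I)c12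
F2 | step 2 | sodium 6-bromo-3-iodo-4-methoxyindol-1-ide | COc1cc(Br)cc2[n-]cc(I)c12.[Na+]
F3 | step 2 | 6-bromo-3-iodo-4-methoxy-1-(triisopropylsilyl)-1H-indole | COc1cc(Br)cc2n([Si](C(C)C)(C(C)C)C(C)C)cc(I)c12
F4 | step 2 | 5-[6-bromo-4-methoxy-1-(triisopropylsilyl)-1H-indol-3-yl]-2-(triisopropylsilyl)-1,3-oxazole | COc1cc(Br)cc2n([Si](C(C)C)(C(C)C)C(C)C)cc(-c3cnc([Si](C(C)C)(C(C)C)C(C)C)o3)c12
F0 | step 4 | none | none
F5 | step 6 | tert-butyl 2-lithio-1H-pyrrole-1-carboxylate | CC(C)(C)OC(=O)n1cccc1[Li]
F6 | step 6 | [1-(tert-butoxycarbonyl)-1H-pyrrol-2-yl]zinc chloride | CC(C)(C)OC(=O)n1cccc1[Zn]Cl
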